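**Retrosynthetic overview**

1. Target 31 comes from the E-olefin 30 by a late Shi epoxidation (C3–C4 oxirane), and 30 from the macrocyclic C7 enone 29 by CBS reduction (C7 carbinol).
2. The 14-membered ring of 29 is closed at C4–C5 from acyclic 27 by a palladium-catalysed ring-opening coupling of a cyclopropanol (C5–C6–C7) with the (E)-alkenyl iodide at C4.
3. Enabling feature: C5 and C6 are unsubstituted ring methylenes and C7 carries oxygen, so C5–C6–C7 can be stored as a strained three-membered carbinol ring whose opening makes C5 a nucleophile and C7 a carbonyl; C4 is the methyl-bearing oxirane carbon and can be carried as an sp2 C–I.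
4. The γ-lactone (O–C14–C1–C15–C16) comes from an indium Barbier allylation/lactonisation joining α-hydroxy aldehyde 23 (C5–C14) and allylic bromide 10 (C1–C4, C15–C18) at C1–C14.
5. Ring order: cyclopropane (temporary, step 8), then γ-lactone (step 13), then 14-membered carbocycle (step 16, cyclopropane consumed), then oxirane (step 18).

Key step: step 16

Remark: cembrane numbering is used for the macrocycle (C1 = ring-fusion carbon bearing C15; C3/C4 = oxirane, C4 with Me-18; C7 = carbinol; C8 = carbon of the exocyclic C19 methylene; C12 = methyl-bearing; C13 = acetoxy; C14 = lactone-oxygen carbon; C16 = lactone carbonyl; C17 = lactone methylene); the SMILES is read as a cis-fused lactone and an oxirane derived from an E-olefin, i.e. 1S,3R,4R,7R,12S,13R,14R.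

**Route**

Step 1
Reactants: 1 pent-3-yn-1-ol
Product: 2 tert-butyldimethyl(pent-3-yn-1-yloxy)silane
Conditions: TBSCl, imidazole, DMF, 0 °C → rt
Reagents that add atoms: tert-butyldimethylsilyl chloride, CC(C)(C)[Si](C)(C)Cl
Why: Standard silylation of a primary alcohol, chosen so that the following hydrozirconation is steered by sterics and not by a metal alkoxide.

Step 2
Reactants: 2 tert-butyldimethyl(pent-3-yn-1-yloxy)silane
Product: 4 (E)-tert-butyl[(4-iodopent-3-en-1-yl)oxy]dimethylsilane, via alkenylzirconocene chloride 3 (not isolated)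
Conditions: Cp2Zr(H)Cl (2.2 equiv), THF, 50 °C; then I2, 0 °C
Reagents that add atoms: iodine, [I][I]
Why: syn-Hydrozirconation with excess reagent should equilibrate zirconium to the less hindered, methyl-bearing alkyne carbon, and iodinolysis with retention should give the E alkenyl iodide (future C3=C4 geometry).

Step 3
Reactants: 4 (E)-tert-butyl[(4-iodopent-3-en-1-yl)oxy]dimethylsilane
Product: 5 (E)-4-iodopent-3-en-1-ol
Conditions: camphorsulfonic acid (cat.), MeOH, 0 °C → rt
Reagents that add atoms: none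
Why: Acid-catalysed methanolysis of a primary silyl ether, to which the alkenyl iodide is inert.

Step 4
Reactants: 5 (E)-4-iodopent-3-en-1-ol
Product: 6 (E)-4-iodopent-3-enal
Conditions: Dess–Martin periodinane, pyridine, CH2Cl2, 0 °C; used at once
Reagents that add atoms: none
Why: Buffered Dess–Martin oxidation should deliver the β,γ-unsaturated aldehyde without moving the double bond into conjugation.

Step 5
Reactants: 6 (E)-4-iodopent-3-enal; 7 methyl propiolate
Product: 9 methyl (5E)-3-hydroxy-6-iodo-2-methylidenehept-5-enoate (racemic), via vinylalane 8 (not isolated)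
Conditions: 7, iBu2AlH, N-methylmorpholine N-oxide, THF, 0 °C; then 6, 0 °C → rt
Reagents that add atoms: none
Why: Hydroalumination of the ynoate gives the α-alumino acrylate, which adds to the aldehyde to give a Baylis–Hillman-type adduct without the amine base that would isomerise the aldehyde; the racemic carbinol centre is erased in step 6.

Step 6
Reactants: 9 methyl (5E)-3-hydroxy-6-iodo-2-methylidenehept-5-enoate
Product: 10 methyl (2Z,5E)-2-(bromomethyl)-6-iodohepta-2,5-dienoate
Conditions: NBS, Me2S, CH2Cl2, 0 °C → rt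
Reagents that add atoms: N-bromosuccinimide, O=C1CCC(=O)N1Br
Why: Activation of the allylic alcohol as an alkoxysulfonium salt and SN2′ delivery of bromide should give the rearranged, conjugated (Z)-allylic bromide typical of Baylis–Hillman adducts.

Step 7
Reactants: 11 5-chloropent-1-yne
Product: 13 2-bromo-5-chloropent-1-ene, via bromoalkenylborane 12 (not isolated)
Conditions: B-bromo-9-BBN, CH2Cl2, 0 °C → rt; then AcOH
Reagents that add atoms: 9-bromo-9-borabicyclo[3.3.1]nonane, BrB1C2CCCC1CCC2
Why: Markovnikov syn-bromoboration of the terminal alkyne followed by protodeboronation gives the 2-bromo-1-alkene (future C8 and C19).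

Step 8
Reactants: 13 2-bromo-5-chloropent-1-ene; 14 1-ethoxycyclopropan-1-ol (cyclopropanone ethyl hemiketal)
Product: 17 1-(5-chloropent-1-en-2-yl)cyclopropan-1-ol, via alkenyllithium 15 (not isolated), via cyclopropanone 16 (not isolated)
Conditions: 13, t-BuLi (2 equiv), Et2O, −78 °C; 14, MeMgBr (1 equiv), THF, −78 → 0 °C; solutions combined, −78 °C → rt
Reagents that add atoms: none
Why: Bromine–lithium exchange (the alkyl chloride is untouched at −78 °C) and 1,2-addition of the alkenyllithium to cyclopropanone released from the hemiketal magnesium salt give the tertiary cyclopropanol that holds C5, C6 and C7.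

Step 9
Reactants: 17 1-(5-chloropent-1-en-2-yl)cyclopropan-1-ol
Product: 18 {[1-(5-chloropent-1-en-2-yl)cyclopropyl]oxy}triethylsilane
Conditions: TESCl, imidazole, DMAP (cat.), DMF, rt
Reagents that add atoms: chlorotriethylsilane, CC[Si](Cl)(CC)CC
Why: Base-mediated silylation masks the acidic, oxidation-sensitive cyclopropanol without the acid that would trigger ring expansion of the alkenylcyclopropanol.

Step 10
Reactants: 19 (E)-but-2-en-1-ol
Product: 20 [(2S,3S)-3-methyloxiran-2-yl]methanol
Conditions: Ti(OiPr)4 (5 mol %), L-(+)-diethyl tartrate (6 mol %), t-BuOOH, 4 Å molecular sieves, CH2Cl2, −20 °C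
Reagents that add atoms: tert-butyl hydroperoxide, CC(C)(C)OO
Why: Sharpless asymmetric epoxidation, in which the L-(+)-tartrate complex delivers oxygen to the face that gives the (2S,3S)-epoxy alcohol; its carbinol-side carbon becomes C13.

Step 11
Reactants: 18 {[1-(5-chloropent-1-en-2-yl)cyclopropyl]oxy}triethylsilane; 20 [(2S,3S)-3-methyloxiran-2-yl]methanol
Product: 22 (2R,3S)-3-methyl-7-{1-[(triethylsilyl)oxy]cyclopropyl}oct-7-ene-1,2-diol, via Grignard reagent 21 (not isolated)
Conditions: 18, Mg, BrCH2CH2Br (cat.), THF, 60 °C; 20, i-PrMgCl (1.0 equiv), THF, −40 °C; then 21, CuI (10 mol %), −40 → 0 °C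
Reagents that add atoms: none
Why: Copper-catalysed SN2 opening of the 2,3-epoxy alkoxide at the methyl-bearing carbon remote from the alkoxide should give the 1,2-diol with inversion, which sets C12 (S) syn to the retained C13 carbinol.

Step 12
Reactants: 22 (2R,3S)-3-methyl-7-{1-[(triethylsilyl)oxy]cyclopropyl}oct-7-ene-1,2-diol
Product: 23 (2R,3S)-2-hydroxy-3-methyl-7-{1-[(triethylsilyl)oxy]cyclopropyl}oct-7-enal
Conditions: TEMPO (10 mol %), N-chlorosuccinimide, n-Bu4NCl (10 mol %), CH2Cl2/aq. NaHCO3, rt; crude product used directly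
Reagents that add atoms: none
Why: Oxoammonium-catalysed oxidation is expected to take the unhindered primary carbinol much faster than the secondary one, and this oxidant does not cleave glycols, so the α-hydroxy aldehyde should form without touching C13.

Step 13
Reactants: 23 (2R,3S)-2-hydroxy-3-methyl-7-{1-[(triethylsilyl)oxy]cyclopropyl}oct-7-enal; 10 methyl (2Z,5E)-2-(bromomethyl)-6-iodohepta-2,5-dienoate
Product: 25 (4S,5R)-5-[(1R,2S)-1-hydroxy-2-methyl-6-{1-[(triethylsilyl)oxy]cyclopropyl}hept-6-en-1-yl]-4-[(2E)-3-iodobut-2-en-1-yl]-3-methylideneoxolan-2-one, via hydroxy ester 24 (not isolated)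
Conditions: In powder, THF/H2O (1:1), rt; then PPTS (cat.), CH2Cl2, rt
Reagents that add atoms: none
Why: Barbier allylation through the γ-carbon of the allylindium, in which chelation of indium by the free C13 hydroxyl and the aldehyde oxygen should direct attack to give the 13,14-syn diol (C14) and the cyclic transition state the syn relation that becomes the cis-lactone (C1), after which mild acid closes the five-membered lactone through the C14 hydroxyl.

Step 14
Reactants: 25 (4S,5R)-5-[(1R,2S)-1-hydroxy-2-methyl-6-{1-[(triethylsilyl)oxy]cyclopropyl}hept-6-en-1-yl]-4-[(2E)-3-iodobut-2-en-1-yl]-3-methylideneoxolan-2-one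
Product: 26 (1R,2S)-1-{(2R,3S)-3-[(2E)-3-iodobut-2-en-1-yl]-4-methylidene-5-oxooxolan-2-yl}-2-methyl-6-{1-[(triethylsilyl)oxy]cyclopropyl}hept-6-en-1-yl acetate
Conditions: Ac2O, pyridine, DMAP (cat.), CH2Cl2, 0 °C → rt
Reagents that add atoms: acetic anhydride, CC(=O)OC(C)=O
Why: Acylation of the only free hydroxyl installs the C13 acetate of the target with retention.

Step 15
Reactants: 26 (1R,2S)-1-{(2R,3S)-3-[(2E)-3-iodobut-2-en-1-yl]-4-methylidene-5-oxooxolan-2-yl}-2-methyl-6-{1-[(triethylsilyl)oxy]cyclopropyl}hept-6-en-1-yl acetate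
Product: 27 (1R,2S)-6-(1-hydroxycyclopropyl)-1-{(2R,3S)-3-[(2E)-3-iodobut-2-en-1-yl]-4-methylidene-5-oxooxolan-2-yl}-2-methylhept-6-en-1-yl acetate
Conditions: Bu4NF, AcOH (1:1), THF, 0 °C
Reagents that add atoms: none
Why: Acetic-acid-buffered fluoride should cleave the cyclopropyl silyl ether without base-induced opening of the cyclopropanol, loss of the acetate or addition to the methylene lactone.

Step 16
Reactants: 27 (1R,2S)-6-(1-hydroxycyclopropyl)-1-{(2R,3S)-3-[(2E)-3-iodobut-2-en-1-yl]-4-methylidene-5-oxooxolan-2-yl}-2-methylhept-6-en-1-yl acetate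
Product: 29 (1S,3E,12S,13R,14R)-13-acetoxy-7-oxocembra-3,8(19),15(17)-trien-16,14-olide, via palladium homoenolate 28 (not isolated)
Conditions: Pd2(dba)3 (7.5 mol %), XPhos (30 mol %), Cs2CO3 (2 equiv), toluene, 70 °C, 27 added by syringe pump (final 1 mM)
Reagents that add atoms: none
Why: Proposed new method: zerovalent palladium should insert into the C4–I bond of the (E)-alkenyl iodide with retention, the caesium cyclopropanolate should replace iodide on palladium, and strain-driven β-carbon elimination of either of the two equivalent ring bonds should turn the C5–C6–C7 cyclopropanol into a palladium homoenolate, an alkyl(alkenyl)palladium held in a 15-membered palladacycle that reductively eliminates to forge C4–C5. The closest known reaction type is the intermolecular palladium-catalysed ring-opening cross-coupling of cyclopropanols with aryl and alkenyl halides, which has not been used to close a macrocycle. The 14-membered carbocycle is closed by C(sp2)–C(sp3) reductive elimination from the palladacycle (formally a 14-endo closure), with the release of cyclopropane strain offsetting the entropic cost, and the same event unmasks the C7 ketone next to the C8 methylene. No stereocentre is created: the E geometry of C3=C4, which later defines the trans-oxirane, is carried over from the iodide, and C1, C12, C13 and C14 are not touched by the weak base. The step needs reductive elimination to outrun β-hydride elimination of the homoenolate and intermolecular coupling, for which the bulky biarylphosphine and slow addition at high dilution are chosen; the E geometry of the iodide also keeps the alkenylpalladium from reaching the lactone methylene.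

Step 17
Reactants: 29 (1S,3E,12S,13R,14R)-13-acetoxy-7-oxocembra-3,8(19),15(17)-trien-16,14-olide
Product: 30 (1S,3E,7R,12S,13R,14R)-13-acetoxy-7-hydroxycembra-3,8(19),15(17)-trien-16,14-olide
Conditions: (S)-2-methyl-CBS-oxazaborolidine (0.5 equiv), catecholborane, toluene, −78 °C; MeOH quench, aqueous work-up
Reagents that add atoms: none
Why: Corey–Bakshi–Shibata reduction, in which the (S)-oxazaborolidine treats the branched alkenyl group as the large substituent and delivers hydride 1,2 to give the (7R)-allylic alcohol, while catecholborane at −78 °C leaves the lactone, the acetate and the olefins alone.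

Step 18
Reactants: 30 (1S,3E,7R,12S,13R,14R)-13-acetoxy-7-hydroxycembra-3,8(19),15(17)-trien-16,14-olide
Product: 31 (1S,3R,4R,7R,12S,13R,14R)-13-acetoxy-3,4-epoxy-7-hydroxycembra-8(19),15(17)-dien-16,14-olide (target)
Conditions: D-fructose-derived Shi ketone (0.5 equiv), KHSO5 (Oxone), K2CO3, Bu4NHSO4, MeCN/dimethoxymethane/aq. Na2B4O7 buffer, 0 °C
Reagents that add atoms: potassium peroxymonosulfate, [K+].[O-]S(=O)(=O)OO
Why: Shi epoxidation, in which the chiral dioxirane should select the electron-rich trisubstituted E-olefin over the 1,1-disubstituted and acrylate olefins and, through its spiro transition state, deliver oxygen to the face that gives the (3R,4R)-oxirane.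

**Compound list**

1 | pent-3-yn-1-ol | CC#CCCO | starting material
2 | tert-butyldimethyl(pent-3-yn-1-yloxy)silane | CC#CCCO[Si](C)(C)C(C)(C)C | intermediate
3 | (E)-alkenylzirconocene chloride from 2 (cyclopentadienyl ligands drawn σ-bonded) | C/C(=C\CCO[Si](C)(C)C(C)(C)C)[Zr](Cl)(C1C=CC=C1)C1C=CC=C1 | intermediate
4 | (E)-tert-butyl[(4-iodopent-3-en-1-yl)oxy]dimethylsilane | C/C(I)=C\CCO[Si](C)(C)C(C)(C)C | intermediate
5 | (E)-4-iodopent-3-en-1-ol | C/C(I)=C\CCO | intermediate
6 | (E)-4-iodopent-3-enal | C/C(I)=C\CC=O | intermediate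
7 | methyl propiolate | C#CC(=O)OC | starting material
8 | [1-(methoxycarbonyl)ethenyl]diisobutylaluminium | C=C(C(=O)OC)[Al](CC(C)C)CC(C)C | intermediate
9 | methyl (5E)-3-hydroxy-6-iodo-2-methylidenehept-5-enoate (racemic) | C=C(C(=O)OC)C(O)C/C=C(\C)I | intermediate
10 | methyl (2Z,5E)-2-(bromomethyl)-6-iodohepta-2,5-dienoate | COC(=O)/C(CBr)=C/C/C=C(\C)I | intermediate
11 | 5-chloropent-1-yne | C#CCCCCl | starting material
12 | (Z)-9-(2-bromo-5-chloropent-1-en-1-yl)-9-borabicyclo[3.3.1]nonane | ClCCC/C(Br)=C/B1C2CCCC1CCC2 | intermediate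
13 | 2-bromo-5-chloropent-1-ene | C=C(Br)CCCCl | intermediate
14 | 1-ethoxycyclopropan-1-ol | CCOC1(O)CC1 | starting material
15 | (5-chloropent-1-en-2-yl)lithium | [Li]C(=C)CCCCl | intermediate
16 | cyclopropanone | O=C1CC1 | intermediate
17 | 1-(5-chloropent-1-en-2-yl)cyclopropan-1-ol | C=C(CCCCl)C1(O)CC1 | intermediate
18 | {[1-(5-chloropent-1-en-2-yl)cyclopropyl]oxy}triethylsilane | C=C(CCCCl)C1(O[Si](CC)(CC)CC)CC1 | intermediate
19 | (E)-but-2-en-1-ol | C/C=C/CO | starting material
20 | [(2S,3S)-3-methyloxiran-2-yl]methanol | C[C@@H]1O[C@H]1CO | intermediate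
21 | {4-[1-(triethylsilyloxy)cyclopropyl]pent-4-en-1-yl}magnesium chloride | C=C(CCC[Mg]Cl)C1(O[Si](CC)(CC)CC)CC1 | intermediate
22 | (2R,3S)-3-methyl-7-{1-[(triethylsilyl)oxy]cyclopropyl}oct-7-ene-1,2-diol | OC[C@H](O)[C@@H](C)CCCC(=C)C1(O[Si](CC)(CC)CC)CC1 | intermediate
23 | (2R,3S)-2-hydroxy-3-methyl-7-{1-[(triethylsilyl)oxy]cyclopropyl}oct-7-enal | O=C[C@H](O)[C@@H](C)CCCC(=C)C1(O[Si](CC)(CC)CC)CC1 | intermediate
24 | methyl (3S,4R,5R,6S)-4,5-dihydroxy-3-[(2E)-3-iodobut-2-en-1-yl]-6-methyl-2-methylidene-10-{1-[(triethylsilyl)oxy]cyclopropyl}undec-10-enoate | C=C(CCC[C@H](C)[C@@H](O)[C@H](O)[C@@H](C/C=C(\C)I)C(=C)C(=O)OC)C1(O[Si](CC)(CC)CC)CC1 | intermediate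
25 | (4S,5R)-5-[(1R,2S)-1-hydroxy-2-methyl-6-{1-[(triethylsilyl)oxy]cyclopropyl}hept-6-en-1-yl]-4-[(2E)-3-iodobut-2-en-1-yl]-3-methylideneoxolan-2-one | C=C(CCC[C@H](C)[C@@H](O)[C@@H]1OC(=O)C(=C)[C@@H]1C/C=C(\C)I)C1(O[Si](CC)(CC)CC)CC1 | intermediate
26 | (1R,2S)-1-{(2R,3S)-3-[(2E)-3-iodobut-2-en-1-yl]-4-methylidene-5-oxooxolan-2-yl}-2-methyl-6-{1-[(triethylsilyl)oxy]cyclopropyl}hept-6-en-1-yl acetate | C=C(CCC[C@H](C)[C@@H](OC(C)=O)[C@@H]1OC(=O)C(=C)[C@@H]1C/C=C(\C)I)C1(O[Si](CC)(CC)CC)CC1 | intermediate
27 | (1R,2S)-6-(1-hydroxycyclopropyl)-1-{(2R,3S)-3-[(2E)-3-iodobut-2-en-1-yl]-4-methylidene-5-oxooxolan-2-yl}-2-methylhept-6-en-1-yl acetate | C=C(CCC[C@H](C)[C@@H](OC(C)=O)[C@@H]1OC(=O)C(=C)[C@@H]1C/C=C(\C)I)C1(O)CC1 | intermediate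
28 | 15-membered alkyl(alkenyl)palladium homoenolate, palladium between C4 and C5 (phosphine omitted) | C=C1CCC[C@H](C)[C@@H](OC(C)=O)[C@@H]2OC(=O)C(=C)[C@@H]2C/C=C(\C)[Pd]CCC1=O | intermediate
29 | (1S,3E,12S,13R,14R)-13-acetoxy-7-oxocembra-3,8(19),15(17)-trien-16,14-olide | C=C1CCC[C@H](C)[C@@H](OC(C)=O)[C@@H]2OC(=O)C(=C)[C@@H]2C/C=C(\C)CCC1=O | intermediate
30 | (1S,3E,7R,12S,13R,14R)-13-acetoxy-7-hydroxycembra-3,8(19),15(17)-trien-16,14-olide | C=C1CCC[C@H](C)[C@@H](OC(C)=O)[C@@H]2OC(=O)C(=C)[C@@H]2C/C=C(\C)CC[C@H]1O | intermediate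
31 | (1S,3R,4R,7R,12S,13R,14R)-13-acetoxy-3,4-epoxy-7-hydroxycembra-8(19),15(17)-dien-16,14-olide | C=C1CCC[C@H](C)[C@@H](OC(C)=O)[C@@H]2OC(=O)C(=C)[C@@H]2C[C@H]2O[C@]2(C)CC[C@H]1O | target

**Step count and risks**

Total step count: 18. Longest linear sequence: 12 steps (steps 1–6, then 13–18).

The three steps most likely to fail:

Step 16 (key step, proposed new method). The ring-closing reductive elimination may lose to β-hydride elimination of the palladium homoenolate, to intermolecular coupling, or to palladium-induced ring expansion of the alkenylcyclopropanol. The fallback keeps the same C4–C5 closure but uses established organozinc chemistry; it sets out from 27 and comes back at 29. Diethylzinc (1.1 equiv, 2,2′-bipyridine, THF/DMSO) would deprotonate the cyclopropanol, and the zinc cyclopropoxide would open to the β-zincio ketone, ethyl{(8S,9R)-9-acetoxy-9-[(2R,3S)-3-((2E)-3-iodobut-2-en-1-yl)-4-methylidene-5-oxooxolan-2-yl]-8-methyl-4-methylidene-3-oxononyl}zinc F1. Slow addition of this preformed homoenolate to Pd(PPh3)4 in THF/DMF at high dilution would then close the ring by alkyl–alkenyl Negishi coupling, with transmetalation from zinc taking the place of β-carbon elimination on palladium.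

Step 13. Chelation control may be lost (Felkin-type addition to the α-hydroxy aldehyde), the syn simple diastereoselection may erode, or lactonisation may go through the C13 hydroxyl. The fallback replaces the aqueous free-hydroxyl Barbier by a Lewis-acid chelate on a protected aldehyde; it sets out from 22 and 10 and comes back at 25. Diol 22 would be converted with 4-methoxybenzaldehyde dimethyl acetal and PPTS into (4R)-2-(4-methoxyphenyl)-4-[(2S)-6-{1-[(triethylsilyl)oxy]cyclopropyl}hept-6-en-2-yl]-1,3-dioxolane F2. Opening with iBu2AlH at the less hindered oxygen would give (2R,3S)-2-[(4-methoxybenzyl)oxy]-3-methyl-7-{1-[(triethylsilyl)oxy]cyclopropyl}oct-7-en-1-ol F3, and Dess–Martin oxidation would give (2R,3S)-2-[(4-methoxybenzyl)oxy]-3-methyl-7-{1-[(triethylsilyl)oxy]cyclopropyl}oct-7-enal F4. Bromide 10 would be turned with Zn and Bu3SnCl in THF/aq. NH4Cl into methyl (2Z,5E)-6-iodo-2-[(tributylstannyl)methyl]hepta-2,5-dienoate F5. Addition of F5 to the MgBr2·OEt2 chelate of F4 in CH2Cl2 at low temperature should give the syn,syn adduct methyl (3S,4R,5R,6S)-4-hydroxy-3-[(2E)-3-iodobut-2-en-1-yl]-5-[(4-methoxybenzyl)oxy]-6-methyl-2-methylidene-10-{1-[(triethylsilyl)oxy]cyclopropyl}undec-10-enoate F6. PPTS would close it to (4S,5R)-4-[(2E)-3-iodobut-2-en-1-yl]-5-[(1R,2S)-1-[(4-methoxybenzyl)oxy]-2-methyl-6-{1-[(triethylsilyl)oxy]cyclopropyl}hept-6-en-1-yl]-3-methylideneoxolan-2-one F7, and DDQ in wet CH2Cl2 would remove the benzyl ether to give 25.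

Step 18. Facial selectivity may be poor if the macrocycle shields the face the catalyst prefers (mismatched double diastereoselection), and the basic medium may cost some acetate. If the oxygen is wanted on the shielded face, it would be delivered there indirectly, before the C7 hydroxyl exists (a free C7 hydroxyl would capture the bromonium ion across the ring). The fallback sets out from 29 and comes back at 31. NBS in wet dimethoxyethane should put bromine on the exposed face of C3 and water on C4 from the other face, to give (1S,3S,4R,12S,13R,14R)-13-acetoxy-3-bromo-4-hydroxy-7-oxocembra-8(19),15(17)-dien-16,14-olide F8. DBU would close the oxirane with inversion at C3 to give (1S,3R,4R,12S,13R,14R)-13-acetoxy-3,4-epoxy-7-oxocembra-8(19),15(17)-dien-16,14-olide F9, and the CBS reduction of step 17 applied to F9 would give 31.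

Further compounds
F1 | step 16 | ethyl{(8S,9R)-9-acetoxy-9-[(2R,3S)-3-((2E)-3-iodobut-2-en-1-yl)-4-methylidene-5-oxooxolan-2-yl]-8-methyl-4-methylidene-3-oxononyl}zinc | CC[Zn]CCC(=O)C(=C)CCC[C@H](C)[C@@H](OC(C)=O)[C@@H]1OC(=O)C(=C)[C@@H]1C/C=C(\C)I
F2 | step 13 | (4R)-2-(4-methoxyphenyl)-4-[(2S)-6-{1-[(triethylsilyl)oxy]cyclopropyl}hept-6-en-2-yl]-1,3-dioxolane (acetal epimers) | COc1ccc(cc1)C2OC[C@H](O2)[C@@H](C)CCCC(=C)C3(O[Si](CC)(CC)CC)CC3
F3 | step 13 | (2R,3S)-2-[(4-methoxybenzyl)oxy]-3-methyl-7-{1-[(triethylsilyl)oxy]cyclopropyl}oct-7-en-1-ol | OC[C@H](OCc1ccc(OC)cc1)[C@@H](C)CCCC(=C)C2(O[Si](CC)(CC)CC)CC2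
F4 | step 13 | (2R,3S)-2-[(4-methoxybenzyl)oxy]-3-methyl-7-{1-[(triethylsilyl)oxy]cyclopropyl}oct-7-enal | O=C[C@H](OCc1ccc(OC)cc1)[C@@H](C)CCCC(=C)C2(O[Si](CC)(CC)CC)CC2
F5 | step 13 | methyl (2Z,5E)-6-iodo-2-[(tributylstannyl)methyl]hepta-2,5-dienoate | COC(=O)/C(C[Sn](CCCC)(CCCC)CCCC)=C/C/C=C(\C)I
F6 | step 13 | methyl (3S,4R,5R,6S)-4-hydroxy-3-[(2E)-3-iodobut-2-en-1-yl]-5-[(4-methoxybenzyl)oxy]-6-methyl-2-methylidene-10-{1-[(triethylsilyl)oxy]cyclopropyl}undec-10-enoate | C=C(CCC[C@H](C)[C@@H](OCc1ccc(OC)cc1)[C@H](O)[C@@H](C/C=C(\C)I)C(=C)C(=O)OC)C2(O[Si](CC)(CC)CC)CC2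
F7 | step 13 | (4S,5R)-4-[(2E)-3-iodobut-2-en-1-yl]-5-[(1R,2S)-1-[(4-methoxybenzyl)oxy]-2-methyl-6-{1-[(triethylsilyl)oxy]cyclopropyl}hept-6-en-1-yl]-3-methylideneoxolan-2-one | C=C(CCC[C@H](C)[C@@H](OCc1ccc(OC)cc1)[C@@H]1OC(=O)C(=C)[C@@H]1C/C=C(\C)I)C2(O[Si](CC)(CC)CC)CC2
F8 | step 18 | (1S,3S,4R,12S,13R,14R)-13-acetoxy-3-bromo-4-hydroxy-7-oxocembra-8(19),15(17)-dien-16,14-olide | C=C1CCC[C@H](C)[C@@H](OC(C)=O)[C@@H]2OC(=O)C(=C)[C@@H]2C[C@H](Br)[C@](C)(O)CCC1=O
F9 | step 18 | (1S,3R,4R,12S,13R,14R)-13-acetoxy-3,4-epoxy-7-oxocembra-8(19),15(17)-dien-16,14-olide | C=C1CCC[C@H](C)[C@@H](OC(C)=O)[C@@H]2OC(=O)C(=C)[C@@H]2C[C@H]2O[C@]2(C)CCC1=O
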